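**Retrosynthetic overview**
1. Target 36 ⇐ hydrogenolysis of the tetradeca-O-benzyl hexamer 35 (ring F 4-OH already free).
2. Rings C, D, E, F: each diaryl ether is cut at the unhindered aryl carbon. The forward reaction is an Ullmann coupling of a 2,6-dioxygenated phenol with a bromobenzaldehyde (17 for rings C, E, F; 26 for ring D). The formyl group then becomes the next phenol by Baeyer–Villiger (Dakin) oxidation.
3. Ring A is the only ring built from acyclic carbon. Its ether oxygen is first attached to ring B as a simple aryloxyacetate (Williamson). The key C–C bond is a crossed Claisen condensation of that ester with the dianion of methyl acetoacetate, followed by Claisen ring closure and aromatisation.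
4. Order: ring B (from 2,4,6-trihydroxybenzaldehyde) → ring A formed on it (steps 5–6) → rings C, D, E, F appended one by one.

Assumption: the target has no stereocentre and its diaryl ether axes rotate freely, so it is a single achiral compound and no stereocontrol is needed.
Convention: where one reagent acts several times on equivalent groups within a step (double or triple benzylation, final hydrogenolysis), the partly reacted species are not listed.

**Route**

Step 1
Reactants: 1 2,4,6-trihydroxybenzaldehyde; 2 methyl bromoacetate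
Product: 3 methyl 2-(4-formyl-3,5-dihydroxyphenoxy)acetate
Conditions: 2 (1.05 equiv), K2CO3 (1.05 equiv), acetone, 0 °C → rt
Reagents that add atoms: none
Why: Williamson ether synthesis; the 4-OH is para to the formyl group and the only one not hydrogen-bonded to it, so it is the most acidic and is alkylated selectively by one equivalent of bromoacetate.

Step 2
Reactants: 3 methyl 2-(4-formyl-3,5-dihydroxyphenoxy)acetate
Product: 4 methyl 2-[3,5-bis(benzyloxy)-4-formylphenoxy]acetate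
Conditions: BnBr (2.5 equiv), K2CO3, DMF, 60 °C
Reagents that add atoms: benzyl bromide BrCc1ccccc1
Why: Williamson etherification of the two chelated ortho-hydroxyls under warmer dipolar conditions; aldehyde and methyl ester are inert to anhydrous K2CO3.

Step 3
Reactants: 4 methyl 2-[3,5-bis(benzyloxy)-4-formylphenoxy]acetate
Product: 6 methyl 2-[3,5-bis(benzyloxy)-4-hydroxyphenoxy]acetate, via aryl formate 5 (not isolated)
Conditions: mCPBA (1.3 equiv), CH2Cl2, 0 °C → rt; then K2CO3 (cat.), MeOH, 0 °C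
Reagents that add atoms: mCPBA OOC(=O)c1cccc(Cl)c1
Why: Baeyer–Villiger (Dakin-type) oxidation; the electron-rich 2,6-dialkoxyaryl group migrates in preference to hydrogen, and mild methanolysis cleaves the formate without touching the methyl ester.

Step 4
Reactants: 6 methyl 2-[3,5-bis(benzyloxy)-4-hydroxyphenoxy]acetate
Product: 7 methyl 2-[3,5-bis(benzyloxy)-4-(methoxymethoxy)phenoxy]acetate
Conditions: MOMCl (1.5 equiv), K2CO3, acetone, rt
Reagents that add atoms: chloromethyl methyl ether COCCl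
Why: O-alkylation to a MOM acetal masks the hindered phenol; it withstands the strong bases of steps 5–8 and can later be removed beside benzyl ethers.

Step 5
Reactants: 7 methyl 2-[3,5-bis(benzyloxy)-4-(methoxymethoxy)phenoxy]acetate; 8 methyl acetoacetate
Product: 10 methyl 6-[3,5-bis(benzyloxy)-4-(methoxymethoxy)phenoxy]-3,5-dioxohexanoate, via acetoacetate dianion 9 (not isolated)
Conditions: 8 (3 equiv), NaH, THF, 0 °C; n-BuLi, 0 °C; then 7, −78 → 0 °C; cold 1 M HCl to pH 4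
Reagents that add atoms: none
Why: Crossed Claisen condensation (Huckin–Weiler dianion acylation); the γ-carbanion attacks the inductively activated α-aryloxy ester and the product is held as its enolate, so excess dianion drives the C–C bond formation.

Step 6
Reactants: 10 methyl 6-[3,5-bis(benzyloxy)-4-(methoxymethoxy)phenoxy]-3,5-dioxohexanoate
Product: 11 2-[3,5-bis(benzyloxy)-4-(methoxymethoxy)phenoxy]benzene-1,3,5-triol
Conditions: NaOMe (6 equiv), MeOH–THF, high dilution, sealed tube, 100 °C; then cold 1 M HCl to pH 4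
Reagents that add atoms: none
Why: Intramolecular Claisen (Dieckmann-type) condensation of the α-aryloxy ketone carbon onto the ester, made irreversible by aromatisation of the cyclohexane-1,3,5-trione; the competing 4-hydroxy-2-pyranone is reopened by methoxide.

Step 7
Reactants: 11 2-[3,5-bis(benzyloxy)-4-(methoxymethoxy)phenoxy]benzene-1,3,5-triol
Product: 12 2-[3,5-bis(benzyloxy)-4-(methoxymethoxy)phenoxy]benzene-1,3,5-triyl triacetate
Conditions: Ac2O, pyridine, DMAP (cat.), rt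
Reagents that add atoms: acetic anhydride CC(=O)OC(C)=O
Why: O-Acetylation gives a stable triacetate and sets up a benzylation free of C-alkylation.

Step 8
Reactants: 12 2-[3,5-bis(benzyloxy)-4-(methoxymethoxy)phenoxy]benzene-1,3,5-triyl triacetate
Product: 14 1,3,5-tris(benzyloxy)-2-[3,5-bis(benzyloxy)-4-(methoxymethoxy)phenoxy]benzene, via trisodium triolate 13 (not isolated)
Conditions: NaH (7 equiv), BnCl (4 equiv), DMF, 0 °C; H2O (3 equiv) added slowly; → rt
Reagents that add atoms: benzyl chloride ClCc1ccccc1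
Why: Deacetylative Williamson benzylation; NaOH formed in situ frees the phenoxides gradually in DMF, where each is O-benzylated at once, avoiding the C-benzylation typical of free phloroglucinols.

Step 9
Reactants: 14 1,3,5-tris(benzyloxy)-2-[3,5-bis(benzyloxy)-4-(methoxymethoxy)phenoxy]benzene
Product: 15 ring-AB phenol 2,6-bis(benzyloxy)-4-[2,4,6-tris(benzyloxy)phenoxy]phenol
Conditions: 3 M HCl, MeOH–THF, 50 °C
Reagents that add atoms: none
Why: Acid-catalysed acetal exchange removes the MOM group; benzyl and diaryl ethers are stable to dilute HCl.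

Step 10
Reactants: 16 4-bromo-2,6-difluorobenzaldehyde
Product: 17 2,6-bis(benzyloxy)-4-bromobenzaldehyde
Conditions: BnOH (2.2 equiv), NaH (2.2 equiv), THF, 0 °C → rt
Reagents that add atoms: benzyl alcohol OCc1ccccc1
Why: Nucleophilic aromatic substitution (SNAr); both fluorides are ortho to the formyl group and far better leaving groups than the para bromide, which is kept for the couplings.

Step 11
Reactants: 15 ring-AB phenol; 17 2,6-bis(benzyloxy)-4-bromobenzaldehyde
Product: 18 ring-ABC aldehyde 2,6-bis(benzyloxy)-4-{2,6-bis(benzyloxy)-4-[2,4,6-tris(benzyloxy)phenoxy]phenoxy}benzaldehyde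
Conditions: CuI (10 mol %), picolinic acid (20 mol %), K3PO4 (2 equiv), DMSO, 90 °C, Ar
Reagents that add atoms: none
Why: Ullmann-type diaryl ether synthesis; the bromide is unhindered and activated by the para formyl group, and the CuI–picolinic acid system accepts 2,6-disubstituted phenols.

Step 12
Reactants: 18 ring-ABC aldehyde
Product: 20 ring-ABC phenol 2,6-bis(benzyloxy)-4-{2,6-bis(benzyloxy)-4-[2,4,6-tris(benzyloxy)phenoxy]phenoxy}phenol, via aryl formate 19 (not isolated)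
Conditions: mCPBA (1.3 equiv), CH2Cl2, 0 °C → rt; then K2CO3 (cat.), MeOH–THF, 0 °C
Reagents that add atoms: mCPBA OOC(=O)c1cccc(Cl)c1
Why: Baeyer–Villiger (Dakin-type) oxidation of the 2,6-dialkoxybenzaldehyde with aryl migration, then formate methanolysis, unveils the next hindered phenol.

Step 13
Reactants: 21 5-bromo-1,2,3-trimethoxybenzene
Product: 23 6-bromo-2,3,4-trimethoxybenzaldehyde, via chloro(methoxy)methyl arene 22 (not isolated)
Conditions: Cl2CHOMe (1.5 equiv), TiCl4 (2 equiv), CH2Cl2, −10 → 0 °C; then ice–water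
Reagents that add atoms: dichloromethyl methyl ether COC(Cl)Cl; water O
Why: Rieche formylation (Friedel–Crafts type); the two free positions are equivalent and each is ortho and para to a methoxy group, so one aldehyde forms with the formyl group between Br and OMe.

Step 14
Reactants: 23 6-bromo-2,3,4-trimethoxybenzaldehyde
Product: 25 6-bromo-2,3,4-trihydroxybenzaldehyde, via aryl borate 24 (not isolated)
Conditions: BBr3 (4.5 equiv), CH2Cl2, −78 °C → rt; then ice–water
Reagents that add atoms: none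
Why: Lewis-acid ether cleavage; BBr3 removes all three methyl groups through aryl borates that hydrolyse on work-up, and aryl bromide and aldehyde survive.

Step 15
Reactants: 25 6-bromo-2,3,4-trihydroxybenzaldehyde
Product: 26 2,3,4-tris(benzyloxy)-6-bromobenzaldehyde
Conditions: BnBr (3.6 equiv), K2CO3, DMF, 60 °C, Ar
Reagents that add atoms: benzyl bromide BrCc1ccccc1
Why: Williamson etherification makes the ring D protection uniform with the rest of the molecule.

Step 16
Reactants: 20 ring-ABC phenol; 26 2,3,4-tris(benzyloxy)-6-bromobenzaldehyde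
Product: 27 ring-ABCD aldehyde 2,3,4-tris(benzyloxy)-6-(aryloxy)benzaldehyde in which aryloxy is the phenoxy residue of 20
Conditions: CuI (20 mol %), picolinic acid (40 mol %), K3PO4 (2 equiv), DMSO, 100 °C, Ar
Reagents that add atoms: none
Why: Ullmann-type coupling; the ortho formyl group accelerates copper insertion into the C–Br bond and the other ortho position is unsubstituted, which offsets the bulk of the phenol.

Step 17
Reactants: 27 ring-ABCD aldehyde
Product: 29 ring-ABCD phenol 2,3,4-tris(benzyloxy)-6-(aryloxy)phenol in which aryloxy is the phenoxy residue of 20, via aryl formate 28 (not isolated)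
Conditions: mCPBA (1.3 equiv), CH2Cl2, 0 °C → rt; then K2CO3 (cat.), MeOH–THF, 0 °C
Reagents that add atoms: mCPBA OOC(=O)c1cccc(Cl)c1
Why: Baeyer–Villiger (Dakin-type) oxidation of the formyl group flanked by aryloxy and benzyloxy groups turns the ring D carbon into the phenol that will carry ring E.

Step 18
Reactants: 29 ring-ABCD phenol; 17 2,6-bis(benzyloxy)-4-bromobenzaldehyde
Product: 30 ring-ABCDE aldehyde 2,6-bis(benzyloxy)-4-(aryloxy)benzaldehyde in which aryloxy is the phenoxy residue of 29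
Conditions: CuI (20 mol %), picolinic acid (40 mol %), K3PO4 (2 equiv), DMSO, 90 °C, Ar
Reagents that add atoms: none
Why: Ullmann-type diaryl ether synthesis with the activated, unhindered bromide 17, as in step 11.

Step 19
Reactants: 30 ring-ABCDE aldehyde
Product: 32 ring-ABCDE phenol 2,6-bis(benzyloxy)-4-(aryloxy)phenol in which aryloxy is the phenoxy residue of 29, via aryl formate 31 (not isolated)
Conditions: mCPBA (1.3 equiv), CH2Cl2, 0 °C → rt; then K2CO3 (cat.), MeOH–THF, 0 °C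
Reagents that add atoms: mCPBA OOC(=O)c1cccc(Cl)c1
Why: Baeyer–Villiger (Dakin-type) oxidation and formate methanolysis, as in step 12.

Step 20
Reactants: 32 ring-ABCDE phenol; 17 2,6-bis(benzyloxy)-4-bromobenzaldehyde
Product: 33 ring-ABCDEF aldehyde 2,6-bis(benzyloxy)-4-(aryloxy)benzaldehyde in which aryloxy is the phenoxy residue of 32
Conditions: CuI (20 mol %), picolinic acid (40 mol %), K3PO4 (2 equiv), DMSO, 90 °C, Ar
Reagents that add atoms: none
Why: Ullmann-type diaryl ether synthesis with the activated bromide 17 installs ring F.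

Step 21
Reactants: 33 ring-ABCDEF aldehyde
Product: 35 ring-ABCDEF phenol 2,6-bis(benzyloxy)-4-(aryloxy)phenol in which aryloxy is the phenoxy residue of 32, via aryl formate 34 (not isolated)
Conditions: mCPBA (1.3 equiv), CH2Cl2, 0 °C → rt; then K2CO3 (cat.), MeOH–THF, 0 °C
Reagents that add atoms: mCPBA OOC(=O)c1cccc(Cl)c1
Why: Baeyer–Villiger (Dakin-type) oxidation supplies the 4-OH of ring F, which needs no protection before the last step.

Step 22
Reactants: 35 ring-ABCDEF phenol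
Product: 36 target hexamer CNP0175585.0
Conditions: H2 (1 atm), Pd(OH)2/C, THF–MeOH (degassed), rt; filtered and concentrated under Ar
Reagents that add atoms: none
Why: Catalytic hydrogenolysis cleaves all fourteen benzyl ethers to toluene and leaves the diaryl ether bonds intact; the air-sensitive polyphenol is kept under argon.

**Compound list**
1 | 2,4,6-trihydroxybenzaldehyde | O=Cc1c(O)cc(O)cc1O | starting material
2 | methyl bromoacetate | COC(=O)CBr | starting material
3 | methyl 2-(4-formyl-3,5-dihydroxyphenoxy)acetate | COC(=O)COc1cc(O)c(C=O)c(O)c1 | intermediate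
4 | methyl 2-[3,5-bis(benzyloxy)-4-formylphenoxy]acetate | COC(=O)COc1cc(OCc2ccccc2)c(C=O)c(OCc2ccccc2)c1 | intermediate
5 | methyl 2-[3,5-bis(benzyloxy)-4-(formyloxy)phenoxy]acetate | COC(=O)COc1cc(OCc2ccccc2)c(OC=O)c(OCc2ccccc2)c1 | intermediate (not isolated)
6 | methyl 2-[3,5-bis(benzyloxy)-4-hydroxyphenoxy]acetate | COC(=O)COc1cc(OCc2ccccc2)c(O)c(OCc2ccccc2)c1 | intermediate
7 | methyl 2-[3,5-bis(benzyloxy)-4-(methoxymethoxy)phenoxy]acetate | COC(=O)COc1cc(OCc2ccccc2)c(OCOC)c(OCc2ccccc2)c1 | intermediate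
8 | methyl acetoacetate | CC(=O)CC(=O)OC | starting material
9 | sodium lithium C2,C4-dianion of methyl acetoacetate | [Na+].[Li+].[CH2-]C(=O)[CH-]C(=O)OC | intermediate (not isolated)
10 | methyl 6-[3,5-bis(benzyloxy)-4-(methoxymethoxy)phenoxy]-3,5-dioxohexanoate | COC(=O)CC(=O)CC(=O)COc1cc(OCc2ccccc2)c(OCOC)c(OCc2ccccc2)c1 | intermediate
11 | 2-[3,5-bis(benzyloxy)-4-(methoxymethoxy)phenoxy]benzene-1,3,5-triol | Oc1cc(O)c(Oc2cc(OCc3ccccc3)c(OCOC)c(OCc3ccccc3)c2)c(O)c1 | intermediate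
12 | 2-[3,5-bis(benzyloxy)-4-(methoxymethoxy)phenoxy]benzene-1,3,5-triyl triacetate | CC(=O)Oc1cc(OC(C)=O)c(Oc2cc(OCc3ccccc3)c(OCOC)c(OCc3ccccc3)c2)c(OC(C)=O)c1 | intermediate
13 | trisodium 2-[3,5-bis(benzyloxy)-4-(methoxymethoxy)phenoxy]benzene-1,3,5-triolate | [Na+].[Na+].[Na+].[O-]c1cc([O-])c(Oc2cc(OCc3ccccc3)c(OCOC)c(OCc3ccccc3)c2)c([O-])c1 | intermediate (not isolated)
14 | 1,3,5-tris(benzyloxy)-2-[3,5-bis(benzyloxy)-4-(methoxymethoxy)phenoxy]benzene | COCOc2c(OCc9ccccc9)cc(Oc1c(OCc9ccccc9)cc(OCc9ccccc9)cc1OCc9ccccc9)cc2OCc9ccccc9 | intermediate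
15 | ring-AB phenol, 2,6-bis(benzyloxy)-4-[2,4,6-tris(benzyloxy)phenoxy]phenol | Oc2c(OCc9ccccc9)cc(Oc1c(OCc9ccccc9)cc(OCc9ccccc9)cc1OCc9ccccc9)cc2OCc9ccccc9 | intermediate
16 | 4-bromo-2,6-difluorobenzaldehyde | O=Cc1c(F)cc(Br)cc1F | starting material
17 | 2,6-bis(benzyloxy)-4-bromobenzaldehyde | O=Cc1c(OCc2ccccc2)cc(Br)cc1OCc1ccccc1 | intermediate
18 | ring-ABC aldehyde, 2,6-bis(benzyloxy)-4-{2,6-bis(benzyloxy)-4-[2,4,6-tris(benzyloxy)phenoxy]phenoxy}benzaldehyde | O=Cc3c(OCc9ccccc9)cc(Oc2c(OCc9ccccc9)cc(Oc1c(OCc9ccccc9)cc(OCc9ccccc9)cc1OCc9ccccc9)cc2OCc9ccccc9)cc3OCc9ccccc9 | intermediate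
19 | ring-ABC aryl formate (formate ester of 20) | O=COc3c(OCc9ccccc9)cc(Oc2c(OCc9ccccc9)cc(Oc1c(OCc9ccccc9)cc(OCc9ccccc9)cc1OCc9ccccc9)cc2OCc9ccccc9)cc3OCc9ccccc9 | intermediate (not isolated)
20 | ring-ABC phenol, 2,6-bis(benzyloxy)-4-{2,6-bis(benzyloxy)-4-[2,4,6-tris(benzyloxy)phenoxy]phenoxy}phenol | Oc3c(OCc9ccccc9)cc(Oc2c(OCc9ccccc9)cc(Oc1c(OCc9ccccc9)cc(OCc9ccccc9)cc1OCc9ccccc9)cc2OCc9ccccc9)cc3OCc9ccccc9 | intermediate
21 | 5-bromo-1,2,3-trimethoxybenzene | COc1cc(Br)cc(OC)c1OC | starting material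
22 | 1-bromo-2-[chloro(methoxy)methyl]-3,4,5-trimethoxybenzene | COC(Cl)c1c(Br)cc(OC)c(OC)c1OC | intermediate (not isolated)
23 | 6-bromo-2,3,4-trimethoxybenzaldehyde | COc1cc(Br)c(C=O)c(OC)c1OC | intermediate
24 | 6-bromo-2,3,4-tris(dibromoboryloxy)benzaldehyde | O=Cc1c(Br)cc(OB(Br)Br)c(OB(Br)Br)c1OB(Br)Br | intermediate (not isolated)
25 | 6-bromo-2,3,4-trihydroxybenzaldehyde | O=Cc1c(Br)cc(O)c(O)c1O | intermediate
26 | 2,3,4-tris(benzyloxy)-6-bromobenzaldehyde | O=Cc1c(Br)cc(OCc2ccccc2)c(OCc2ccccc2)c1OCc1ccccc1 | intermediate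
27 | ring-ABCD aldehyde, 2,3,4-tris(benzyloxy)-6-(aryloxy)benzaldehyde, aryloxy = phenoxy residue of 20 | O=Cc4c(Oc3c(OCc9ccccc9)cc(Oc2c(OCc9ccccc9)cc(Oc1c(OCc9ccccc9)cc(OCc9ccccc9)cc1OCc9ccccc9)cc2OCc9ccccc9)cc3OCc9ccccc9)cc(OCc9ccccc9)c(OCc9ccccc9)c4OCc9ccccc9 | intermediate
28 | ring-ABCD aryl formate (formate ester of 29) | O=COc4c(Oc3c(OCc9ccccc9)cc(Oc2c(OCc9ccccc9)cc(Oc1c(OCc9ccccc9)cc(OCc9ccccc9)cc1OCc9ccccc9)cc2OCc9ccccc9)cc3OCc9ccccc9)cc(OCc9ccccc9)c(OCc9ccccc9)c4OCc9ccccc9 | intermediate (not isolated)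
29 | ring-ABCD phenol, 2,3,4-tris(benzyloxy)-6-(aryloxy)phenol, aryloxy = phenoxy residue of 20 | Oc4c(Oc3c(OCc9ccccc9)cc(Oc2c(OCc9ccccc9)cc(Oc1c(OCc9ccccc9)cc(OCc9ccccc9)cc1OCc9ccccc9)cc2OCc9ccccc9)cc3OCc9ccccc9)cc(OCc9ccccc9)c(OCc9ccccc9)c4OCc9ccccc9 | intermediate
30 | ring-ABCDE aldehyde, 2,6-bis(benzyloxy)-4-(aryloxy)benzaldehyde, aryloxy = phenoxy residue of 29 | O=Cc5c(OCc9ccccc9)cc(Oc4c(Oc3c(OCc9ccccc9)cc(Oc2c(OCc9ccccc9)cc(Oc1c(OCc9ccccc9)cc(OCc9ccccc9)cc1OCc9ccccc9)cc2OCc9ccccc9)cc3OCc9ccccc9)cc(OCc9ccccc9)c(OCc9ccccc9)c4OCc9ccccc9)cc5OCc9ccccc9 | intermediate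
31 | ring-ABCDE aryl formate (formate ester of 32) | O=COc5c(OCc9ccccc9)cc(Oc4c(Oc3c(OCc9ccccc9)cc(Oc2c(OCc9ccccc9)cc(Oc1c(OCc9ccccc9)cc(OCc9ccccc9)cc1OCc9ccccc9)cc2OCc9ccccc9)cc3OCc9ccccc9)cc(OCc9ccccc9)c(OCc9ccccc9)c4OCc9ccccc9)cc5OCc9ccccc9 | intermediate (not isolated)
32 | ring-ABCDE phenol, 2,6-bis(benzyloxy)-4-(aryloxy)phenol, aryloxy = phenoxy residue of 29 | Oc5c(OCc9ccccc9)cc(Oc4c(Oc3c(OCc9ccccc9)cc(Oc2c(OCc9ccccc9)cc(Oc1c(OCc9ccccc9)cc(OCc9ccccc9)cc1OCc9ccccc9)cc2OCc9ccccc9)cc3OCc9ccccc9)cc(OCc9ccccc9)c(OCc9ccccc9)c4OCc9ccccc9)cc5OCc9ccccc9 | intermediate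
33 | ring-ABCDEF aldehyde, 2,6-bis(benzyloxy)-4-(aryloxy)benzaldehyde, aryloxy = phenoxy residue of 32 | O=Cc6c(OCc9ccccc9)cc(Oc5c(OCc9ccccc9)cc(Oc4c(Oc3c(OCc9ccccc9)cc(Oc2c(OCc9ccccc9)cc(Oc1c(OCc9ccccc9)cc(OCc9ccccc9)cc1OCc9ccccc9)cc2OCc9ccccc9)cc3OCc9ccccc9)cc(OCc9ccccc9)c(OCc9ccccc9)c4OCc9ccccc9)cc5OCc9ccccc9)cc6OCc9ccccc9 | intermediate
34 | ring-ABCDEF aryl formate (formate ester of 35) | O=COc6c(OCc9ccccc9)cc(Oc5c(OCc9ccccc9)cc(Oc4c(Oc3c(OCc9ccccc9)cc(Oc2c(OCc9ccccc9)cc(Oc1c(OCc9ccccc9)cc(OCc9ccccc9)cc1OCc9ccccc9)cc2OCc9ccccc9)cc3OCc9ccccc9)cc(OCc9ccccc9)c(OCc9ccccc9)c4OCc9ccccc9)cc5OCc9ccccc9)cc6OCc9ccccc9 | intermediate (not isolated)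
35 | ring-ABCDEF phenol, 2,6-bis(benzyloxy)-4-(aryloxy)phenol, aryloxy = phenoxy residue of 32 | Oc6c(OCc9ccccc9)cc(Oc5c(OCc9ccccc9)cc(Oc4c(Oc3c(OCc9ccccc9)cc(Oc2c(OCc9ccccc9)cc(Oc1c(OCc9ccccc9)cc(OCc9ccccc9)cc1OCc9ccccc9)cc2OCc9ccccc9)cc3OCc9ccccc9)cc(OCc9ccccc9)c(OCc9ccccc9)c4OCc9ccccc9)cc5OCc9ccccc9)cc6OCc9ccccc9 | intermediate
36 | CNP0175585.0 (achiral hexameric phlorotannin) | Oc1cc(O)c(Oc2cc(O)c(Oc3cc(O)c(Oc4cc(O)c(O)c(O)c4Oc4cc(O)c(Oc5cc(O)c(O)c(O)c5)c(O)c4)c(O)c3)c(O)c2)c(O)c1 | target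

**Summary**
Total steps: 22. Longest linear sequence: 18 steps (1–9, 11–12, 16–22). The side branches are step 10 (compound 17) and steps 13–15 (compound 26).

**Three steps most likely to fail, each with a fallback**

Step 6 (ring closure of 10 to the phloroglucinol). The nucleophilic carbon is only singly activated, so the reaction may stop at the 4-hydroxy-2-pyranone, give intermolecular aldol products, or fragment by retro-Claisen cleavage. The fallback takes ring A from the aromatic pool; it sets out from 1 (using 17 from step 10) and comes back to the route at 15. Compound 1 is perbenzylated (BnBr, K2CO3, DMF, 80 °C) to 2,4,6-tris(benzyloxy)benzaldehyde F1. Oxidation with mCPBA gives 2,4,6-tris(benzyloxy)phenyl formate F2, and methanolysis gives 2,4,6-tris(benzyloxy)phenol F3. Ullmann coupling of this hindered phenol with 17 (CuI, picolinic acid, K3PO4, DMSO, 90 °C) gives 2,6-bis(benzyloxy)-4-[2,4,6-tris(benzyloxy)phenoxy]benzaldehyde F4. A second Baeyer–Villiger oxidation gives 2,6-bis(benzyloxy)-4-[2,4,6-tris(benzyloxy)phenoxy]phenyl formate F5, and methanolysis delivers 15, from which step 11 continues unchanged.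

Step 5 (crossed Claisen condensation). The strongly basic dianion may enolise the α-aryloxy ester instead of acylating. The fallback replaces the dianion by a neutral silyl dienolate; it sets out from 7 and comes back at 10. Saponification (LiOH, THF–H2O) gives 2-[3,5-bis(benzyloxy)-4-(methoxymethoxy)phenoxy]acetic acid F6. Neutral chlorination with 1-chloro-N,N,2-trimethylprop-1-en-1-amine, which spares the MOM group, gives 2-[3,5-bis(benzyloxy)-4-(methoxymethoxy)phenoxy]acetyl chloride F7. This acylates the terminal carbon of commercial 1-methoxy-1,3-bis(trimethylsilyloxy)buta-1,3-diene (CH2Cl2, −78 → 20 °C), and mild aqueous work-up gives 10.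

Step 16 (Ullmann coupling of the hindered phenol 20 with the ortho-substituted bromide 26). Both partners are crowded and the phenol is prone to oxidation under copper. The fallback uses metal-free SNAr on the fluoro analogue; it sets out from 20 and comes back at 27. Commercial 5-fluoro-1,2,3-trimethoxybenzene F8 is formylated as in step 13 through 2-[chloro(methoxy)methyl]-1-fluoro-3,4,5-trimethoxybenzene F9 to 6-fluoro-2,3,4-trimethoxybenzaldehyde F10. BBr3 cleaves the methyl ethers through 6-fluoro-2,3,4-tris(dibromoboryloxy)benzaldehyde F11 to 6-fluoro-2,3,4-trihydroxybenzaldehyde F12. Benzylation (BnBr, K2CO3, DMF) gives 2,3,4-tris(benzyloxy)-6-fluorobenzaldehyde F13. The phenoxide of 20 then displaces the fluoride ortho to the formyl group (Cs2CO3, DMSO, 120 °C) to give 27.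

**Further compounds**
F1 | step 6 | 2,4,6-tris(benzyloxy)benzaldehyde | O=Cc1c(OCc2ccccc2)cc(OCc2ccccc2)cc1OCc1ccccc1
F2 | step 6 | 2,4,6-tris(benzyloxy)phenyl formate | O=COc1c(OCc2ccccc2)cc(OCc2ccccc2)cc1OCc1ccccc1
F3 | step 6 | 2,4,6-tris(benzyloxy)phenol | Oc1c(OCc2ccccc2)cc(OCc2ccccc2)cc1OCc1ccccc1
F4 | step 6 | 2,6-bis(benzyloxy)-4-[2,4,6-tris(benzyloxy)phenoxy]benzaldehyde | O=Cc2c(OCc9ccccc9)cc(Oc1c(OCc9ccccc9)cc(OCc9ccccc9)cc1OCc9ccccc9)cc2OCc9ccccc9
F5 | step 6 | 2,6-bis(benzyloxy)-4-[2,4,6-tris(benzyloxy)phenoxy]phenyl formate | O=COc2c(OCc9ccccc9)cc(Oc1c(OCc9ccccc9)cc(OCc9ccccc9)cc1OCc9ccccc9)cc2OCc9ccccc9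
F6 | step 5 | 2-[3,5-bis(benzyloxy)-4-(methoxymethoxy)phenoxy]acetic acid | OC(=O)COc1cc(OCc2ccccc2)c(OCOC)c(OCc2ccccc2)c1
F7 | step 5 | 2-[3,5-bis(benzyloxy)-4-(methoxymethoxy)phenoxy]acetyl chloride | ClC(=O)COc1cc(OCc2ccccc2)c(OCOC)c(OCc2ccccc2)c1
F8 | step 16 | 5-fluoro-1,2,3-trimethoxybenzene (commercial) | COc1cc(F)cc(OC)c1OC
F9 | step 16 | 2-[chloro(methoxy)methyl]-1-fluoro-3,4,5-trimethoxybenzene | COC(Cl)c1c(F)cc(OC)c(OC)c1OC
F10 | step 16 | 6-fluoro-2,3,4-trimethoxybenzaldehyde | COc1cc(F)c(C=O)c(OC)c1OC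
F11 | step 16 | 6-fluoro-2,3,4-tris(dibromoboryloxy)benzaldehyde | O=Cc1c(F)cc(OB(Br)Br)c(OB(Br)Br)c1OB(Br)Br
F12 | step 16 | 6-fluoro-2,3,4-trihydroxybenzaldehyde | O=Cc1c(F)cc(O)c(O)c1O
F13 | step 16 | 2,3,4-tris(benzyloxy)-6-fluorobenzaldehyde | O=Cc1c(F)cc(OCc2ccccc2)c(OCc2ccccc2)c1OCc1ccccc1
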